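At the first reading, 0.625 d, Tuesday's run held more isomer of the product per target than Friday's, 3.18 against 1.05. Those two runs shared their substrate and free catalyst charges but differed in other conformer, 10 mM against 2.5 mM, so I used that difference to reckon the new flask.

in all of them: substrate 20 mM
- Friday's: other conformer 2.5 mM; free catalyst 82 µM; run made earlier
- Tuesday's: other conformer 10 mM; free catalyst 82 µM; run made earlier
- Monday's: other conformer 5 mM; free catalyst 160 µM; run made earlier
- flask: other conformer 5.00 mM; free catalyst 82 µM; time 15 d

- Friday's (time / d: isomer of the product / %, target / %): 0.625: 4.4, 4.2; 1.67: 6.0, 5.7; 3.00: 6.3, 6.4; 5.00: 6.6, 6.8; 6.00: 6.6, 7.4; 10.0: 6.5, 8.2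
- Tuesday's (time / d: isomer of the product / %, target / %): 0.625: 10.8, 3.4; 1.67: 13.1, 4.6; 3.00: 13.6, 5.8; 5.00: 14.4, 5.0; 6.00: 13.9, 5.4; 10.0: 14.5, 6.1
- Monday's (time / d: isomer of the product / %, target / %): 0.833: 11.6, 7.0; 2.50: 12.8, 9.2; 4.00: 12.3, 9.3; 6.00: 12.6, 10.0; 10.0: 12.7, 10.4

(scatter of a reading: 0.3 percentage points)



* ratio of isomer of the product to target at 50 min
* ratio of isomer of the product to target at 15 d
* which of isomer of the product and target there is more of at 15 d

I called the rise of the isomer-to-target ratio per unit of other conformer charged per substrate, at the first reading, the selectivity factor; Tuesday's and Friday's runs put it at 5.68. That line leaves an intercept of 0.338, a part of the ratio that does not follow the charge of other conformer. The flask has 0.250 of other conformer per substrate, so the line gave it 1.76 at 0.625 d.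

But the question stands at 50 min, and the intercept was the weak link. I read it as isomer made from conformer that substrate supplied after the charge, and so let it grow in proportion to time. At 0.0556 of the reading's time I reckoned it at 0.0188, and my early ratio for the flask became 1.44. The same interpolation between the two runs' last readings, at 10.0 d, gave the flask 1.32, which I carried unchanged to 15 d as my estimate, with isomer of the product ahead of target.

The forecast gave 2.15 and 1.18, with isomer of the product ahead. Its early figure stood above mine and its late figure below mine; its ground for the first was “the conformer is about 9 times more reactive, estimated from depletion”.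

The flask gave 1.51 at 50 min and 1.42 at 15 d, with isomer of the product ahead, 9.91 % against 6.95 % of target.

    free catalyst + other conformer → free catalyst + isomer of the product (k = 570 /M/h)
    substrate ⇌ other conformer (K = 0.110, k = 0.00730 /h)
    substrate + free catalyst → free catalyst + target (k = 99.0 /M/h)
    2 free catalyst → spent catalyst (k = 180 /M/h)
    2 substrate → homo dimer (k = 5.20 /M/h)

My reckoning with the selectivity factor of 5.68 had given this flask 1.44 at 50 min, and the flask's 1.51 stood 1.05 times that. The neighbouring flask, with 2.0 mM of other conformer, takes the same reckoning: the factor times its 0.100 of conformer per substrate, plus the same small 0.0188, gives 0.586. That neighbouring flask gave 0.615 at 50 min. At 15 d target led there, 7.45 % against 6.16 % of isomer of the product, a ratio of 0.827.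

All runs stem from a simulated flask on assumed constants, and the scatter is random.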